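**Two ratios.** A percentage point counts for much in the delta run, where the isomer of the product A never read above 2 %. There its ratio to target read 0.125 at 2.00 h but 0 at 4.00 h, and the second has no logarithm at all.

| flask | starting material | remark | time |
|---|---|---|---|
| delta | 0.075 M | run made earlier |  |
| flask | 0.050 M |  | 3.0 d |

- delta (time / h: isomer of the product A / %, target / %): 2.00: 2, 16; 4.00: 0, 27; 5.00: 1, 30; 8.00: 1, 36

(standard deviation of a reading: 1.5 percentage points)

- what was read earlier has a scatter of 1.5 percentage points, one standard deviation
- a reading or a percentage of target counts all its forms, free or not

- ratio of isomer of the product A to target at 40 min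
- ratio of isomer of the product A to target at 3.0 d
- which of isomer of the product A and target there is more of at 3.0 d

**Pooling them.** Those two isomer readings differ by 2 percentage points, with 1.5 points of scatter on each, so I didn't trust either ratio and pooled the delta run. I got 0.0367, or −1.44 in powers of ten: the pooled ratio, the summed isomer readings over the summed target readings, a read selectivity. For the new flask I committed to it at 40 min, which lies 0.477 decades before the first reading. But 3.0 d lies 0.954 decades beyond the last, so there I kept it as a lower mark.

**The forecast.** It gave 0.03 at 40 min, under my pooled ratio, and 0.12 at 3.0 d, adding: “The target very probably still leads”.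

**The result.** The flask gave 0.0415 and 0.265, with target ahead, 24.7 % against 6.55 %.

    intermediate ⇌ isomer of the product A (K = 2.50, k = 0.450 h⁻¹)
    starting material + target ⇌ idle adduct, settled at all times (K = 120 L mol⁻¹)
    target ⇌ isomer of the product B (K = 2.80, k = 0.240 h⁻¹)
    starting material → intermediate (k = 0.110 h⁻¹)
    intermediate ⇌ target (K = 8.90, k = 11.0 h⁻¹)

**Neighbour flask.** Measured from the pooled ratio, this flask stood 0.0534 decades up at 40 min and 0.859 decades up at 3.0 d. The neighbour flask, charged with 0.12 M of starting material, gave 0.0400 at 40 min, which is 0.0374 decades up. At 3.0 d it gave 0.223, which is 0.784 decades up. By then the neighbour flask held 57.5 % of its charge as isomer of the product B.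

(The runs were generated by integration for substances that don't exist.)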